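**Strategy**

The target is an acylphloroglucinol in which the carbonyl carbon C1 on the trihydroxybenzene ring and the terminal phenyl ring are linked by an unfunctionalised chain of ten methylene groups (C2–C11). Everything rests on cutting this chain between C6 and C7, two plain methylene carbons, and rejoining them by an alkyl–alkyl Suzuki–Miyaura coupling after polarity reversal of the phenyl-bearing half through hydroboration. In one operation the primary alkylborane from 5-phenylpent-1-ene and 9-BBN is joined to the primary bromide of 6-bromo-1-(2,4,6-trimethoxyphenyl)hexan-1-one, which already carries the ketone and the masked phloroglucinol ring. A Friedel–Crafts acylation before and a global demethylation after complete the route.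

Key step: step 2

Remark on the chemistry: the chain is numbered from the carbonyl carbon (C1) to the carbon bearing the phenyl ring (C11). The target has no stereocentre, so no stereocontrol is needed.

**Route**

Step 1
Reactants: 1 1,3,5-trimethoxybenzene; 2 6-bromohexanoyl chloride
Product: 3 6-bromo-1-(2,4,6-trimethoxyphenyl)hexan-1-one
Conditions: AlCl3 (1.1 equiv), CH2Cl2, 0 °C; ice/aq. HCl work-up
Reagents that add atoms: none
Why: Friedel–Crafts acylation of a C3-symmetric, strongly activated arene can give only one regioisomer, the new acyl group deactivates the ring against a second acylation, and the primary alkyl bromide should be inert at 0 °C.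

Step 2
Reactants: 3 6-bromo-1-(2,4,6-trimethoxyphenyl)hexan-1-one; 4 5-phenylpent-1-ene; 5 9-borabicyclo[3.3.1]nonane (9-BBN)
Product: 7 11-phenyl-1-(2,4,6-trimethoxyphenyl)undecan-1-one, via 9-(5-phenylpentyl)-9-borabicyclo[3.3.1]nonane 6 (not isolated)
Conditions: 4 (1.3 equiv), 9-BBN (1.25 equiv, 0.5 M in THF), 0 °C → rt; then 3, Pd(OAc)2 (4 mol %), PCy3 (8 mol %), K3PO4·H2O (1.3 equiv), THF, rt
Reagents that add atoms: none
Why: 9-BBN adds to the terminal alkene of 4 with anti-Markovnikov regioselectivity to give the primary alkylborane 6; Pd(0)/PCy3 then inserts into the primary C–Br bond of 3 by an SN2-type oxidative addition, the base-activated borate transfers its primary 5-phenylpentyl group to palladium, and reductive elimination forms the C(sp3)–C(sp3) bond between C6 and C7. The closest known reaction type is the B-alkyl Suzuki–Miyaura coupling of unactivated primary alkyl bromides bearing β-hydrogens with alkyl-9-BBN reagents under Pd/trialkylphosphine catalysis at room temperature. No ring is closed and no stereocentre is created. The step needs reductive elimination to outrun β-hydride elimination of the alkylpalladium intermediates, which the bulky, electron-rich PCy3 ligand and the mild temperature should secure, and it needs transfer of the primary alkyl group rather than the secondary B–C bonds of the bicyclic cage, which is inherent to 9-BBN. Chemoselectivity toward the ketone is secured because all B–H is consumed by the slight excess of 4 before 3 is added, and the carbonyl flanked by two ortho-methoxy groups is hindered and should not be affected by hydrated K3PO4 at room temperature.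

Step 3
Reactants: 7 11-phenyl-1-(2,4,6-trimethoxyphenyl)undecan-1-one
Product: 8 11-phenyl-1-(2,4,6-trihydroxyphenyl)undecan-1-one
Conditions: BBr3 (6 equiv), CH2Cl2, −78 °C → rt (40 °C if needed); then H2O, 0 °C
Reagents that add atoms: none
Why: BBr3 cleavage of aryl methyl ethers (O–B coordination, then SN2 attack of bromide on the methyl group) is assisted by chelation to the ketone for the two ortho ethers and driven by excess reagent for the para ether, while the ketone, the saturated chain and the phenyl ring are inert and aqueous hydrolysis of the aryl borates frees the triphenol.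

**Compound list**

1 | 1,3,5-trimethoxybenzene | COc1cc(OC)cc(OC)c1 | starting material
2 | 6-bromohexanoyl chloride | O=C(Cl)CCCCCBr | starting material
3 | 6-bromo-1-(2,4,6-trimethoxyphenyl)hexan-1-one | COc1cc(OC)c(C(=O)CCCCCBr)c(OC)c1 | intermediate
4 | 5-phenylpent-1-ene | C=CCCCc1ccccc1 | starting material
5 | 9-borabicyclo[3.3.1]nonane (9-BBN) | B1C2CCCC1CCC2 | starting material
6 | 9-(5-phenylpentyl)-9-borabicyclo[3.3.1]nonane | c1ccccc1CCCCCB1C2CCCC1CCC2 | intermediate
7 | 11-phenyl-1-(2,4,6-trimethoxyphenyl)undecan-1-one | COc1cc(OC)c(C(=O)CCCCCCCCCCc2ccccc2)c(OC)c1 | intermediate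
8 | 11-phenyl-1-(2,4,6-trihydroxyphenyl)undecan-1-one | O=C(CCCCCCCCCCc1ccccc1)c1c(O)cc(O)cc1O | target

**Step count**

Total steps: 3. Longest linear sequence: 3 steps (1 → 3 → 7 → 8).

**Steps most likely to fail**

1. Step 2. Transmetalation from boron may be slow, so that β-hydride elimination or protodehalogenation of the alkylpalladium intermediate competes with coupling. Residual B–H could also transfer hydride to the ketone. The fallback sets out from compound 1 and comes back at compound 7; it builds the same C6–C7 link as an alkene. Compound 1 is acylated with hept-6-enoic acid (C=CCCCCC(=O)O) activated as its mixed anhydride with trifluoroacetic anhydride (CH2Cl2, rt), which should give 1-(2,4,6-trimethoxyphenyl)hept-6-en-1-one F1. Olefin cross-metathesis of this ketone with an excess of 6-phenylhex-1-ene (C=CCCCCc1ccccc1) under a second-generation Grubbs catalyst (CH2Cl2, 40 °C) should give (E)-11-phenyl-1-(2,4,6-trimethoxyphenyl)undec-6-en-1-one F2, expected as an E/Z mixture. Hydrogenation (H2, Pd/C, EtOAc, rt) should then saturate the C6=C7 bond and deliver compound 7.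

2. Step 3. Ether cleavage may stop after the two chelation-assisted ortho groups, leaving the para methyl ether. Prolonged exposure to the Lewis acid may instead strip the acyl group from the electron-rich ring. The fallback sets out from compound 6 (made from 4 and 5 as in step 2) and comes back at compound 8; it avoids protecting groups altogether. Compound 6 is coupled with ethyl 6-bromohexanoate (CCOC(=O)CCCCCBr) under the Pd(OAc)2/PCy3/K3PO4·H2O conditions of step 2, forming the same C6–C7 bond and giving ethyl 11-phenylundecanoate F3. Saponification (NaOH, EtOH/H2O, then aq. HCl) should give 11-phenylundecanoic acid F4, and oxalyl chloride with catalytic DMF in CH2Cl2 should give 11-phenylundecanoyl chloride F5. Friedel–Crafts C-acylation of phloroglucinol (Oc1cc(O)cc(O)c1) with this chloride (AlCl3, CH2Cl2/MeNO2, rt) should give compound 8 directly.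

3. Step 1. AlCl3 chelated to the product ketone may remove an ortho methyl group, or may exchange bromide for chloride at the primary carbon. The fallback sets out from compound 1 and comes back at compound 3; it replaces the acylium/AlCl3 chemistry by a Houben–Hoesch reaction. Compound 1 and 6-bromohexanenitrile (N#CCCCCCBr) are treated with dry HCl gas and catalytic ZnCl2 in Et2O at 0 °C. This should precipitate 6-bromo-1-(2,4,6-trimethoxyphenyl)hexan-1-iminium chloride F6, which is hydrolysed in warm water to compound 3.

**Further compounds**

F1 | step 2 | 1-(2,4,6-trimethoxyphenyl)hept-6-en-1-one | COc1cc(OC)c(C(=O)CCCCC=C)c(OC)c1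
F2 | step 2 | (E)-11-phenyl-1-(2,4,6-trimethoxyphenyl)undec-6-en-1-one | COc1cc(OC)c(C(=O)CCCC/C=C/CCCCc2ccccc2)c(OC)c1
F3 | step 3 | ethyl 11-phenylundecanoate | CCOC(=O)CCCCCCCCCCc1ccccc1
F4 | step 3 | 11-phenylundecanoic acid | OC(=O)CCCCCCCCCCc1ccccc1
F5 | step 3 | 11-phenylundecanoyl chloride | ClC(=O)CCCCCCCCCCc1ccccc1
F6 | step 1 | 6-bromo-1-(2,4,6-trimethoxyphenyl)hexan-1-iminium chloride | COc1cc(OC)c(C(=[NH2+])CCCCCBr)c(OC)c1.[Cl-]
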